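## Structural features

Compound 21 is a depside: two benzene rings joined by one aryl ester bond, from the C1 carboxyl carbon of ring A to the C4 oxygen of ring B. Ring A is a pentasubstituted resorcinol (C1 ester carbonyl, C2 OH, C3 CHO, C4 OH, C5 H, C6 CH3). Ring B is a methyl benzoate with C2 OCH3, C3 CH3, the ester oxygen at C4, C5 H and C6 CH3. There is no stereocentre, so every problem is positional. The fragile points are the aryl ester link (an activated ester, open to alkoxide, hydroxide and amines), the aldehyde between two free phenols, and the electron-rich ring A (oxidation, alkylation at C5). The ring B methyl ether sits ortho to an ester, which rules out late Lewis-acid dealkylation as a way to free the ring A phenols. The real difficulty is to place one carbon at the aldehyde level at C3 of ring A, not at C5, and to tell four phenolic oxygens apart while the ester link survives. The key step uses the fact that in ring A the C1 carboxyl is para to the C4 oxygen and ortho to the C6 methyl. Ring A atoms C1, C2, C3 and C6 are then pyranone atoms C5, C4, C3 and C6 of a 6-methyl-2-pyranone-5-carboxylate, and C4–C5 is a ketene acetal unit that takes the place of the CO2 bridge.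

## Logic of the disconnections

21 to 19. The ether bond on the ring A C2 oxygen and the two acetal C–O bonds at the C3 carbon are added back. The aldehyde and the C2 phenol must be masked while ring A is made. No skeletal simplification results, but the two most reactive groups are taken out of play. The forward step must drop both masks in one acidic operation, through 20, without touching the aryl ester, the methyl ester or the methyl ether.

19 to 13 and 15. Ring A is cut at C3–C4 and C5–C6. The C4 oxygen para to the carboxyl and the unsubstituted C5 mark C4–C5 as the two carbons of 15, and the rest as pyranone 13. A benzene ring with five different substituents becomes a heterocycle built by simple condensations. The forward step must bond the CH2 of 15 to pyranone C6 and its acetal carbon to C3, and 16, 17 and 18 must collapse in the same flask.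

15 to 14. Only an O–Si bond is cut. 14 is enolised and silylated on oxygen.

13 to 12 to 11. The pyranone C4–O ether bond is cut first, then the acetal C–O bonds. Both masks trace back to one β-chlorovinyl aldehyde. The acetal has to go on first, while the carbonyl is still a normal electrophilic aldehyde, and the chloride has to be displaced without a strong alkoxide, because 12 carries an aryl ester and an acidic 6-methyl group.

11 to 9. The C3–CHO bond and the C4–Cl bond are cut. C3 is the only nucleophilic carbon of 9, so the formyl carbon can enter nowhere else. The forward step passes through 10 and must leave the 6-methyl group alone.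

9 to 7 and 8. The pyranone is cut at C4–C5 and O1–C2. Pyranone C2, C3 and C4 come from 8, and C5, C6, the methyl group and the ester come from 7. The forward step needs C-acylation at the active methylene before ring closure through the enol oxygen, under acid conditions that the aryl ester tolerates.

7 to 4 and 5. The aryl ester C–O bond, the future depside link, is cut. Making it here, through 6, avoids a late coupling of a hindered, fully substituted benzoic acid with a hindered phenol. The price is that every later step must spare this ester.

4 to 3 to 2 to 1. The O–CH3 bond on the C2 oxygen and a temporary benzyl ether on the C4 oxygen are cut. In 1 the C4 phenol is the more reactive one, the reverse of what 21 needs. It is therefore blocked, the chelated C2 phenol is methylated, and the block is removed.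

## Other disconnections considered

Alternative 1: The cut goes through C1–C2 and C5–C6 of ring A. It leads to aryl allenoate A2 (the buta-2,3-dienoate of 4) and the 2-allyl bis(silyloxy)diene A3.
- Forward step: A3 would add across the conjugated double bond of A2, CH2 terminus to the central allene carbon and ketene acetal carbon to the α-carbon. Acid work-up would expel the ethoxy group and move the exocyclic double bond into the ring to give A1.
- In favour: both phenols are free from the start. The C3 carbon is fixed by the diene as firmly as by the pyranone, so the two plans are equal on positional control. The cycloaddition is polar and normal-demand and should run at or below room temperature, which is milder than the thermal pyranone reaction, a point on which it is the better. A2 is about two operations from 4, so the way to the ring-forming step is shorter.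
- Against: C3 arrives as a three-carbon allyl group. Two carbons must be removed again by alkene isomerisation and oxidative cleavage on an easily oxidised resorcinol, which probably needs protection. That makes three to five steps after the key step against one. A2 is an activated ester of an allenic acid, prone to oligomerise and to transfer its acyl group. A3 is a tetrasubstituted silyl dienol ether, hard to obtain as one isomer and hindered at its reacting end.
- Comparison: the step count is about equal. The alternative wins on mildness and on having no protecting groups in the ring-forming step. The chosen plan wins on delivering C3 at the right oxidation level and on a one-step end game.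

Alternative 2: The cut goes through C1–C2, C2–C3 and C4–C5 of ring A (Danheiser benzannulation). It leads to diazo ketone A5 and siloxyalkyne A6.
- Forward step: photochemical Wolff rearrangement of A5 would give vinylketene A7. This would add to A6 in a (2+2) sense. Four-electron opening of the cyclobutenone, six-electron closure and tautomerisation would give A4.
- In favour: all substituents of ring A are assembled in one operation. The formyl carbon is already an acetal at C3 and the two oxygens are differentiated (free C2 OH, silylated C4 oxygen), so it is equal to the chosen plan on positional control. Its end game (fluoride and mild acid, no benzyl cation to trap) is better than that of the chosen plan.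
- Against: A5 needs diazoalkane or diazo-transfer chemistry on a half-ester that already carries the aryl ester link, a hazard the chosen plan avoids. A6 is a sensitive ynol silyl ether with a multistep preparation. Irradiation of aryl esters invites photo-Fries rearrangement. A7 has an electron-poor acrylate terminus and can dimerise or be trapped before it meets A6.
- Comparison: the two plans are equal on structure. The alternative is more elegant mechanistically but more fragile. On step economy it is equal at best, with two fragments of three to four steps each, and it is worse on safety.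

Alternative 3: The cut is the C1–C6 bond of ring A (retro-aldol). It leads to the aryl 3,5,7-trioxooctanoate A9.
- Forward step: mild base would make chain C2 attack the C7 ketone. Dehydration and enolisation would give orsellinate A8, which lacks the formyl group.
- In favour: it is biomimetic, uses cheap reagents, needs no protecting groups on ring A, and is the shortest way to the depside skeleton. It is better than the chosen plan on step count up to that point and on mechanistic simplicity.
- Against: A9 is an activated aryl ester. Lactonisation of the C5 enol oxygen onto it, with release of 4, competes with the aldol closure and is helped by the good aryloxide leaving group. Base can also cleave the link directly. A8 then needs electrophilic formylation that must choose C3 over C5 of ring A, both activated by the two hydroxyls, and over the free position of ring B. That choice is the central problem of the target and is left open here.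
- Comparison: the alternative is shorter and simpler. The chosen plan spends three or four more steps to settle the formyl position before the ring exists and to keep the ester link out of basic media.

Key step: step 10

Remark on the chemistry:
- 21 is achiral. The only stereogenic compound on the route is the transient bicyclic lactone 16, which forms as a racemate and loses both centres on aromatisation.
- The atom mapping of 13 and 19 onto 21 was checked (pyranone C3, C4, C5, C6 become ring A C3, C2, C1, C6; the carbons of 15 become C5 and C4) and needs no correction.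
- Two design choices on the way to 13 depart from the obvious ones. The acetal is made by aprotic silyl transfer, so no free diol meets the C4–Cl bond. The chloride is displaced under weak-base, amine-catalysed conditions instead of with a sodium alkoxide.
- A free formyl group is not carried into the key step, because O=CH–C3=C4 would be a 1-oxadiene open to hetero-Diels–Alder reaction with 15.
- LiN(iPr)2 solution, 4-methoxybenzyl alcohol and 1,2-bis(trimethylsilyloxy)ethane are taken as purchased.

## Steps

Step 1
Reactants: 1 methyl 2,4-dihydroxy-3,6-dimethylbenzoate (atraric acid)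
Product: 2 methyl 4-(benzyloxy)-2-hydroxy-3,6-dimethylbenzoate
Conditions: BnBr (1.05 equiv), K2CO3, acetone, reflux
Reagents that add atoms: benzyl bromide, BrCc1ccccc1
Why: Williamson etherification; the 2-OH is held in a hydrogen bond to the ester carbonyl and is flanked on both sides, so under weak-base conditions only the free, more acidic 4-OH should be alkylated.

Step 2
Reactants: 2 methyl 4-(benzyloxy)-2-hydroxy-3,6-dimethylbenzoate
Product: 3 methyl 4-(benzyloxy)-2-methoxy-3,6-dimethylbenzoate
Conditions: MeI (3 equiv), K2CO3, DMF, 50 °C
Reagents that add atoms: iodomethane, CI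
Why: Williamson O-methylation; with the 4-oxygen capped the chelated 2-OH is the only acidic site, and excess MeI in a dipolar aprotic solvent should overcome its low reactivity without touching the methyl ester.

Step 3
Reactants: 3 methyl 4-(benzyloxy)-2-methoxy-3,6-dimethylbenzoate
Product: 4 methyl 4-hydroxy-2-methoxy-3,6-dimethylbenzoate
Conditions: H2 (1 atm), 10% Pd/C, EtOAc–MeOH, rt
Reagents that add atoms: none
Why: Hydrogenolysis of a benzyl aryl ether over palladium; the esters, the methyl ether and the ring methyl groups are inert, and benzyl was chosen because it survives the basic methylation of step 2.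

Step 4
Reactants: 4 methyl 4-hydroxy-2-methoxy-3,6-dimethylbenzoate; 5 2,2,6-trimethyl-4H-1,3-dioxin-4-one
Product: 7 3-methoxy-4-(methoxycarbonyl)-2,5-dimethylphenyl 3-oxobutanoate, via acetylketene 6 (not isolated)
Conditions: xylenes, 135 °C, acetone distilled off
Reagents that add atoms: none
Why: Thermal retro-hetero-Diels–Alder reaction of the dioxinone releases acetylketene 6, which adds the phenolic O–H (acylketene acetoacetylation); the conditions are neutral, so the methyl ester is not exchanged, and removal of acetone drives the reaction.

Step 5
Reactants: 7 3-methoxy-4-(methoxycarbonyl)-2,5-dimethylphenyl 3-oxobutanoate; 8 malonyl dichloride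
Product: 9 3-methoxy-4-(methoxycarbonyl)-2,5-dimethylphenyl 4-hydroxy-6-methyl-2-oxo-2H-pyran-5-carboxylate
Conditions: 8 (1.2 equiv), ClCH2CH2Cl, rt → 50 °C, N2 sweep
Reagents that add atoms: none
Why: Known 4-hydroxy-2-pyranone synthesis from β-keto esters and malonyl dichloride: C-acylation at the active methylene, then ring closure of the ketone enol oxygen on the second acyl chloride; the medium is acidic, which the aryl and methyl esters tolerate.

Step 6
Reactants: 9 3-methoxy-4-(methoxycarbonyl)-2,5-dimethylphenyl 4-hydroxy-6-methyl-2-oxo-2H-pyran-5-carboxylate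
Product: 11 3-methoxy-4-(methoxycarbonyl)-2,5-dimethylphenyl 4-chloro-3-formyl-6-methyl-2-oxo-2H-pyran-5-carboxylate, via iminium chloride 10 (not isolated)
Conditions: POCl3 (2.5 equiv), DMF, 0 → 60 °C; then ice–water, rapid extraction
Reagents that add atoms: N,N-dimethylformamide, CN(C)C=O; phosphoryl chloride, O=P(Cl)(Cl)Cl; water, O
Why: Vilsmeier–Haack reaction: C3, the enol β-carbon and the only nucleophilic ring carbon of the 4-hydroxypyranone, is formylated while the vinylogous acid OH becomes the vinylogous acid chloride, as with 4-hydroxycoumarins, and cold hydrolysis of iminium salt 10 frees the aldehyde. Ring B is too electron-poor for this weak electrophile.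

Step 7
Reactants: 11 3-methoxy-4-(methoxycarbonyl)-2,5-dimethylphenyl 4-chloro-3-formyl-6-methyl-2-oxo-2H-pyran-5-carboxylate
Product: 12 3-methoxy-4-(methoxycarbonyl)-2,5-dimethylphenyl 4-chloro-3-(1,3-dioxolan-2-yl)-6-methyl-2-oxo-2H-pyran-5-carboxylate
Conditions: Me3SiOCH2CH2OSiMe3 (1.5 equiv), Me3SiOTf (5 mol %), CH2Cl2, −78 → −20 °C; pyridine quench
Reagents that add atoms: 1,2-bis(trimethylsilyloxy)ethane, C[Si](C)(C)OCCO[Si](C)(C)C
Why: Noyori acetalisation by silyl transfer; no free alcohol, water or protic acid is present, so the doubly activated C4–Cl bond is not attacked, and the aldehyde of a β-chlorovinyl aldehyde is still a normal electrophilic carbonyl group at this stage.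

Step 8
Reactants: 12 3-methoxy-4-(methoxycarbonyl)-2,5-dimethylphenyl 4-chloro-3-(1,3-dioxolan-2-yl)-6-methyl-2-oxo-2H-pyran-5-carboxylate
Product: 13 3-methoxy-4-(methoxycarbonyl)-2,5-dimethylphenyl 3-(1,3-dioxolan-2-yl)-4-[(4-methoxybenzyl)oxy]-6-methyl-2-oxo-2H-pyran-5-carboxylate
Conditions: 4-MeOC6H4CH2OH (1.3 equiv), DABCO (0.2 equiv), Cs2CO3 (1.5 equiv), MeCN, 0 °C → rt
Reagents that add atoms: 4-methoxybenzyl alcohol, COc1ccc(CO)cc1
Why: Addition–elimination (vinylic substitution) at C4 of a 4-chloro-2-pyranone, a vinylogous acyl chloride; DABCO serves as nucleophilic catalyst so that a carbonate base suffices, and the absence of a stoichiometric strong alkoxide should spare the aryl ester, the lactone and the acidic 6-methyl group.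

Step 9
Reactants: 14 trimethylsilyl acetate
Product: 15 1,1-bis(trimethylsilyloxy)ethene
Conditions: LiN(iPr)2 (1.1 equiv), THF, −78 °C; Me3SiCl (1.2 equiv), −78 °C → rt; distillation
Reagents that add atoms: chlorotrimethylsilane, C[Si](C)(C)Cl
Why: Kinetic enolisation of the silyl ester and O-silylation of the lithium enolate by the hard electrophile Me3SiCl gives the bis(silyl) ketene acetal, which is distilled and used fresh.

Step 10
Reactants: 13 3-methoxy-4-(methoxycarbonyl)-2,5-dimethylphenyl 3-(1,3-dioxolan-2-yl)-4-[(4-methoxybenzyl)oxy]-6-methyl-2-oxo-2H-pyran-5-carboxylate; 15 1,1-bis(trimethylsilyloxy)ethene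
Product: 19 3-methoxy-4-(methoxycarbonyl)-2,5-dimethylphenyl 3-(1,3-dioxolan-2-yl)-4-hydroxy-2-[(4-methoxybenzyl)oxy]-6-methylbenzoate, via bicyclic lactone adduct 16 (not isolated), via bis(silyloxy)cyclohexadiene 17 (not isolated), via aryl trimethylsilyl ether 18 (not isolated)
Conditions: 15 (4 equiv), toluene, 105 °C, sealed tube; then THF–aq. NH4Cl, rt
Reagents that add atoms: none
Why: This is an inverse-electron-demand Diels–Alder reaction of a 2-pyranone-5-carboxylate with a ketene acetal, the reaction type known for coumalates and 3-acylpyranones. The nucleophilic CH2 of 15 should attack pyranone C6, the carbon conjugated to both the C5 ester and the lactone carbonyl, and the developing oxocarbenium carbon then closes on C3 in an asynchronous, possibly zwitterionic (4+2) process that gives the 2-oxabicyclo[2.2.2]octenone 16. Ring A is thus closed by cycloaddition, with C5–C6 and C3–C4 formed in the same event. Cycloreversion of 16 expels CO2 to give cyclohexadiene 17, 1,2-elimination of Me3SiOH aromatises it to 18, and the mild aqueous work-up frees the C4 phenol. The two bridgehead centres of 16 arise as a racemate and vanish on aromatisation, so no stereocontrol is required. The selectivity needed is regiochemical (CH2 to C6, acetal carbon to C3) and chemical (the pyranone diene, not the formyl carbon or C4): the first follows from the polarisation by the C5 ester and the ring oxygen, the second from the dioxolane, which removes the 1-oxadiene and the β-alkoxy enal that a free aldehyde would offer. The aryl ester, methyl ester, benzyl-type ether and acetal should be inert under these neutral thermal conditions.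

Step 11
Reactants: 19 3-methoxy-4-(methoxycarbonyl)-2,5-dimethylphenyl 3-(1,3-dioxolan-2-yl)-4-hydroxy-2-[(4-methoxybenzyl)oxy]-6-methylbenzoate
Product: 21 2'-O-methylatranorin [3-methoxy-4-(methoxycarbonyl)-2,5-dimethylphenyl 3-formyl-2,4-dihydroxy-6-methylbenzoate], via dihydroxy dioxolane 20 (not isolated)
Conditions: CF3CO2H–CH2Cl2 (1:4), anisole (10 equiv), 0 °C; then H2O, rt
Reagents that add atoms: water, O
Why: Acidolysis of the 4-methoxybenzyl aryl ether (SN1 ionisation, the cation is trapped by anisole in a Friedel–Crafts alkylation so that it cannot alkylate C5 of ring A) gives 20; added water then hydrolyses the aryl dioxolane, pulled by the doubly hydrogen-bonded aldehyde. The aryl ester, methyl ester and methyl ether are stable to CF3CO2H.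

## Compound list

1 | methyl 2,4-dihydroxy-3,6-dimethylbenzoate (atraric acid) | COC(=O)c1c(C)cc(O)c(C)c1O | starting material
2 | methyl 4-(benzyloxy)-2-hydroxy-3,6-dimethylbenzoate | COC(=O)c1c(C)cc(OCc2ccccc2)c(C)c1O | intermediate
3 | methyl 4-(benzyloxy)-2-methoxy-3,6-dimethylbenzoate | COC(=O)c1c(C)cc(OCc2ccccc2)c(C)c1OC | intermediate
4 | methyl 4-hydroxy-2-methoxy-3,6-dimethylbenzoate | COC(=O)c1c(C)cc(O)c(C)c1OC | intermediate
5 | 2,2,6-trimethyl-4H-1,3-dioxin-4-one | CC1=CC(=O)OC(C)(C)O1 | starting material
6 | acetylketene (but-1-ene-1,3-dione) | CC(=O)C=C=O | intermediate (not isolated)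
7 | 3-methoxy-4-(methoxycarbonyl)-2,5-dimethylphenyl 3-oxobutanoate | CC(=O)CC(=O)Oc1cc(C)c(C(=O)OC)c(OC)c1C | intermediate
8 | malonyl dichloride | O=C(Cl)CC(Cl)=O | starting material
9 | 3-methoxy-4-(methoxycarbonyl)-2,5-dimethylphenyl 4-hydroxy-6-methyl-2-oxo-2H-pyran-5-carboxylate | CC1=C(C(=O)Oc2cc(C)c(C(=O)OC)c(OC)c2C)C(O)=CC(=O)O1 | intermediate
10 | N-{[4-chloro-5-{[3-methoxy-4-(methoxycarbonyl)-2,5-dimethylphenoxy]carbonyl}-6-methyl-2-oxo-2H-pyran-3-yl]methylidene}-N-methylmethanaminium chloride | CC1=C(C(=O)Oc2cc(C)c(C(=O)OC)c(OC)c2C)C(Cl)=C(C=[N+](C)C)C(=O)O1.[Cl-] | intermediate (not isolated)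
11 | 3-methoxy-4-(methoxycarbonyl)-2,5-dimethylphenyl 4-chloro-3-formyl-6-methyl-2-oxo-2H-pyran-5-carboxylate | CC1=C(C(=O)Oc2cc(C)c(C(=O)OC)c(OC)c2C)C(Cl)=C(C=O)C(=O)O1 | intermediate
12 | 3-methoxy-4-(methoxycarbonyl)-2,5-dimethylphenyl 4-chloro-3-(1,3-dioxolan-2-yl)-6-methyl-2-oxo-2H-pyran-5-carboxylate | CC1=C(C(=O)Oc2cc(C)c(C(=O)OC)c(OC)c2C)C(Cl)=C(C2OCCO2)C(=O)O1 | intermediate
13 | 3-methoxy-4-(methoxycarbonyl)-2,5-dimethylphenyl 3-(1,3-dioxolan-2-yl)-4-[(4-methoxybenzyl)oxy]-6-methyl-2-oxo-2H-pyran-5-carboxylate | CC1=C(C(=O)Oc2cc(C)c(C(=O)OC)c(OC)c2C)C(OCc2ccc(OC)cc2)=C(C2OCCO2)C(=O)O1 | intermediate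
14 | trimethylsilyl acetate | CC(=O)O[Si](C)(C)C | starting material
15 | 1,1-bis(trimethylsilyloxy)ethene | C=C(O[Si](C)(C)C)O[Si](C)(C)C | intermediate
16 | 3-methoxy-4-(methoxycarbonyl)-2,5-dimethylphenyl 4-(1,3-dioxolan-2-yl)-5-[(4-methoxybenzyl)oxy]-1-methyl-3-oxo-8,8-bis(trimethylsilyloxy)-2-oxabicyclo[2.2.2]oct-5-ene-6-carboxylate (racemic; one enantiomer written, the two bridgeheads are tied together by the bicycle) | C[C@]12CC(O[Si](C)(C)C)(O[Si](C)(C)C)[C@](C3OCCO3)(C(=O)O1)C(OCc1ccc(OC)cc1)=C2C(=O)Oc1cc(C)c(C(=O)OC)c(OC)c1C | intermediate (not isolated)
17 | 3-methoxy-4-(methoxycarbonyl)-2,5-dimethylphenyl 5-(1,3-dioxolan-2-yl)-6-[(4-methoxybenzyl)oxy]-2-methyl-4,4-bis(trimethylsilyloxy)cyclohexa-1,5-diene-1-carboxylate | CC1=C(C(=O)Oc2cc(C)c(C(=O)OC)c(OC)c2C)C(OCc2ccc(OC)cc2)=C(C2OCCO2)C(O[Si](C)(C)C)(O[Si](C)(C)C)C1 | intermediate (not isolated)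
18 | 3-methoxy-4-(methoxycarbonyl)-2,5-dimethylphenyl 3-(1,3-dioxolan-2-yl)-2-[(4-methoxybenzyl)oxy]-6-methyl-4-(trimethylsilyloxy)benzoate | COc1ccc(COc2c(C3OCCO3)c(O[Si](C)(C)C)cc(C)c2C(=O)Oc2cc(C)c(C(=O)OC)c(OC)c2C)cc1 | intermediate (not isolated)
19 | 3-methoxy-4-(methoxycarbonyl)-2,5-dimethylphenyl 3-(1,3-dioxolan-2-yl)-4-hydroxy-2-[(4-methoxybenzyl)oxy]-6-methylbenzoate | COc1ccc(COc2c(C3OCCO3)c(O)cc(C)c2C(=O)Oc2cc(C)c(C(=O)OC)c(OC)c2C)cc1 | intermediate
20 | 3-methoxy-4-(methoxycarbonyl)-2,5-dimethylphenyl 3-(1,3-dioxolan-2-yl)-2,4-dihydroxy-6-methylbenzoate | COC(=O)c1c(C)cc(OC(=O)c2c(C)cc(O)c(C3OCCO3)c2O)c(C)c1OC | intermediate (not isolated)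
21 | 2'-O-methylatranorin, 3-methoxy-4-(methoxycarbonyl)-2,5-dimethylphenyl 3-formyl-2,4-dihydroxy-6-methylbenzoate | COC(=O)c1c(C)cc(OC(=O)c2c(C)cc(O)c(C=O)c2O)c(C)c1OC | target

## Step count and least certain steps

Total: 11 steps. Longest linear sequence: 10 steps (steps 1 to 8, then 10 and 11). Step 9 is a one-step side branch.

Step 10 (key step). The cycloaddition may fail to start: C6 is fully substituted and the 4-alkoxy group raises the acceptor level of the diene, while 15 slowly rearranges to its C-silyl isomer on heating or passes silicon to the acidic 6-methyl position. The first C–C bond may also form and then stall as an open silyl-transfer Michael adduct that never closes on the hindered C3. The fallback sets out from 13 and replaces the silyl ketene acetal by a ketene dialkyl acetal, the dienophile class with the firmest precedent, which is robust to heat and cannot transfer silicon. This is 1,1-bis(benzyloxy)ethene F1, made by dehydrohalogenation of the corresponding haloacetal. Heating 13 with F1 in mesitylene at 140 °C should give, after loss of CO2 and benzyl alcohol, 3-methoxy-4-(methoxycarbonyl)-2,5-dimethylphenyl 4-(benzyloxy)-3-(1,3-dioxolan-2-yl)-2-[(4-methoxybenzyl)oxy]-6-methylbenzoate F2. BCl3 with pentamethylbenzene in CH2Cl2 at −78 °C should then remove both benzyl-type ethers and, on aqueous work-up, the acetal, while the ring B methyl ether is expected to stay at this temperature. The route is rejoined at 21.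

Step 8. Proton abstraction from the vinylogously acidic 6-methyl group may stall the substitution or lead to self-condensation at C4. Alkoxide may add at C6 or C2 and open the ring, or take the acyl group off the aryl ester. The fallback sets out from 12 and brings the oxygen in as a weakly basic carboxylate. CsOAc in DMF at 50 °C should add at C4 and expel chloride, and a second acetate should take over the acetyl group. Buffered work-up at pH 5 would give 3-methoxy-4-(methoxycarbonyl)-2,5-dimethylphenyl 3-(1,3-dioxolan-2-yl)-4-hydroxy-6-methyl-2-oxo-2H-pyran-5-carboxylate F3. This is used at once, because the acidic 4-OH sits next to the acetal. A Mitsunobu reaction (4-methoxybenzyl alcohol, PPh3, diisopropyl azodicarboxylate, THF, 0 °C), which is known to favour the 4-oxygen of 4-hydroxy-2-pyranones, then rejoins the route at 13. The ether oxygen now comes from the pyranone and not from an alkoxide.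

Step 6. The chloroiminium reagent may condense with the activated 6-methyl group alongside C3 formylation, and the very labile C4–Cl bond may hydrolyse during aqueous work-up. The fallback sets out from 9 and separates formylation from chlorination. HC(OEt)3 and aniline in hot 2-propanol should give 3-methoxy-4-(methoxycarbonyl)-2,5-dimethylphenyl 3-(anilinomethylidene)-6-methyl-2,4-dioxo-3,4-dihydro-2H-pyran-5-carboxylate F4. Aqueous acid in THF should hydrolyse it to 3-methoxy-4-(methoxycarbonyl)-2,5-dimethylphenyl 3-formyl-4-hydroxy-6-methyl-2-oxo-2H-pyran-5-carboxylate F5. Oxalyl chloride with catalytic DMF in CH2Cl2 at 0 °C then converts the vinylogous acid into its chloride with non-aqueous work-up, and the route is rejoined at 11.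

Step 5. Self-condensation of 8 may outrun C-acylation of the weakly enolised aryl acetoacetate, or acylation may occur on the enol oxygen. The fallback sets out from 7 and builds the ring in two controlled stages. Magnesium-mediated C-acylation (MgCl2, pyridine, CH2Cl2, 0 °C) with methyl 3-chloro-3-oxopropanoate should give 1-[3-methoxy-4-(methoxycarbonyl)-2,5-dimethylphenyl] 5-methyl 2-acetyl-3-oxopentanedioate F6. Acid-promoted lactonisation of the acetyl enol oxygen onto the methyl ester (TsOH, toluene, 80 °C, loss of methanol) then rejoins the route at 9. Attack on the aryl ester is geometrically excluded because it would form a four-membered ring.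

## Further compounds

F1 | step 10 | 1,1-bis(benzyloxy)ethene | C=C(OCc1ccccc1)OCc1ccccc1
F2 | step 10 | 3-methoxy-4-(methoxycarbonyl)-2,5-dimethylphenyl 4-(benzyloxy)-3-(1,3-dioxolan-2-yl)-2-[(4-methoxybenzyl)oxy]-6-methylbenzoate | COc1ccc(COc2c(C3OCCO3)c(OCc3ccccc3)cc(C)c2C(=O)Oc2cc(C)c(C(=O)OC)c(OC)c2C)cc1
F3 | step 8 | 3-methoxy-4-(methoxycarbonyl)-2,5-dimethylphenyl 3-(1,3-dioxolan-2-yl)-4-hydroxy-6-methyl-2-oxo-2H-pyran-5-carboxylate | CC1=C(C(=O)Oc2cc(C)c(C(=O)OC)c(OC)c2C)C(O)=C(C2OCCO2)C(=O)O1
F4 | step 6 | 3-methoxy-4-(methoxycarbonyl)-2,5-dimethylphenyl 3-(anilinomethylidene)-6-methyl-2,4-dioxo-3,4-dihydro-2H-pyran-5-carboxylate (exocyclic double bond geometry not fixed, tautomeric) | CC1=C(C(=O)Oc2cc(C)c(C(=O)OC)c(OC)c2C)C(=O)C(=CNc2ccccc2)C(=O)O1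
F5 | step 6 | 3-methoxy-4-(methoxycarbonyl)-2,5-dimethylphenyl 3-formyl-4-hydroxy-6-methyl-2-oxo-2H-pyran-5-carboxylate | CC1=C(C(=O)Oc2cc(C)c(C(=O)OC)c(OC)c2C)C(O)=C(C=O)C(=O)O1
F6 | step 5 | 1-[3-methoxy-4-(methoxycarbonyl)-2,5-dimethylphenyl] 5-methyl 2-acetyl-3-oxopentanedioate (enolised; the methine centre is configurationally labile) | COC(=O)CC(=O)C(C(C)=O)C(=O)Oc1cc(C)c(C(=O)OC)c(OC)c1C
A1 | alternative 1 | 3-methoxy-4-(methoxycarbonyl)-2,5-dimethylphenyl 2,4-dihydroxy-6-methyl-3-(prop-2-enyl)benzoate | C=CCc1c(O)cc(C)c(C(=O)Oc2cc(C)c(C(=O)OC)c(OC)c2C)c1O
A2 | alternative 1 | 3-methoxy-4-(methoxycarbonyl)-2,5-dimethylphenyl buta-2,3-dienoate | C=C=CC(=O)Oc1cc(C)c(C(=O)OC)c(OC)c1C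
A3 | alternative 1 | 1-ethoxy-2-(prop-2-enyl)-1,3-bis(trimethylsilyloxy)buta-1,3-diene (geometry of the tetrasubstituted double bond not defined) | C=CCC(C(=C)O[Si](C)(C)C)=C(OCC)O[Si](C)(C)C
A4 | alternative 2 | 3-methoxy-4-(methoxycarbonyl)-2,5-dimethylphenyl 3-(diethoxymethyl)-2-hydroxy-6-methyl-4-(triisopropylsilyloxy)benzoate | CCOC(OCC)c1c(O[Si](C(C)C)(C(C)C)C(C)C)cc(C)c(C(=O)Oc2cc(C)c(C(=O)OC)c(OC)c2C)c1O
A5 | alternative 2 | 3-methoxy-4-(methoxycarbonyl)-2,5-dimethylphenyl (2E)-5-diazo-3-methyl-4-oxopent-2-enoate | O=C(/C=C(C)/C(=O)C=[N+]=[N-])Oc1cc(C)c(C(=O)OC)c(OC)c1C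
A6 | alternative 2 | (3,3-diethoxyprop-1-yn-1-yloxy)triisopropylsilane | CCOC(OCC)C#CO[Si](C(C)C)(C(C)C)C(C)C
A7 | alternative 2 | 3-methoxy-4-(methoxycarbonyl)-2,5-dimethylphenyl (2E)-3-methyl-5-oxopenta-2,4-dienoate | O=C=C/C(C)=C/C(=O)Oc1cc(C)c(C(=O)OC)c(OC)c1C
A8 | alternative 3 | 3-methoxy-4-(methoxycarbonyl)-2,5-dimethylphenyl 2,4-dihydroxy-6-methylbenzoate | Cc1cc(O)cc(O)c1C(=O)Oc1cc(C)c(C(=O)OC)c(OC)c1C
A9 | alternative 3 | 3-methoxy-4-(methoxycarbonyl)-2,5-dimethylphenyl 3,5,7-trioxooctanoate | CC(=O)CC(=O)CC(=O)CC(=O)Oc1cc(C)c(C(=O)OC)c(OC)c1C
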